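## Structural features

The target is a flavonol, a 2-aryl-3-hydroxy-4H-chromen-4-one. Its phloroglucinol-type ring A (5-OH, 7-OH) is fused to the γ-pyranone ring C, and ring C carries ring B at C2. Ring B is a 4'-hydroxyphenyl group flanked at C3' and C5' by two 3-methylbut-2-enyl (prenyl) chains, so it is symmetric about the C1'–C4' axis. There is no stereocentre and no stereogenic double bond, so no stereochemical relationship has to be controlled. The fragile parts are the two ortho-prenylphenol units, which close to 2,2-dimethylchromans under acid and are attacked by halogens, peracids and dioxiranes, and the polyphenolic flavonol anion, which is oxidised by air in base. The real difficulty is to build ring C with its C3 hydroxyl, normally an electrophilic oxidation or halogenation, without touching the prenyl alkenes and without a final acidic deprotection. The key step exploits the 4'-oxygen, which is para to C1' and so conjugated with C2. As a phenoxide it can push electrons through ring B into a leaving group on the carbon that becomes C2, which lets the ring A oxygen O1 move from the spiro carbon of a five-membered benzofuranone (the future C3) to C2. Ring A is a 2,4,6-trioxygenated benzoyl unit, so its two oxygens ortho to the carbonyl become equivalent once unmasked.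

## Logic of the disconnections

**11 to 7.** The O1–C2 bond of ring C is cut and O1 is reconnected to C3. Ring C contracts to a five-membered ring, and C2 and C3 are bridged by the oxygen that becomes the 3-hydroxyl; the three phenolic O–H bonds are exchanged for O–Si bonds. The cut is made here because 7 already holds every carbon and oxygen of 11 at the final oxidation level, so no oxidant acts once the prenylphenol is free. The gain is that ring C and the C3 hydroxyl reduce to the epoxide of an arylidene benzofuranone. Ring A carries the same silyl group as the 4'-oxygen, so the reagent that triggers the rearrangement also unveils 11. Acetal protection of ring A was set aside because it would need acid afterwards, a hazardous chloromethyl ether and two more operations. The demand on the forward step is a 4'-phenoxide generated under non-acidic, non-oxidising conditions, and six-membered capture of the opened intermediate by the ring A oxygen.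

**7 to 6.** Both C–O bonds of the oxirane are cut. An α,β-epoxy ketone comes from its enone and a peroxide anion, the one oxidant class that separates the electron-poor exocyclic alkene from the two electron-rich prenyl alkenes. The gain is the loss of both stereocentres and the extra oxygen, leaving a planar, achiral aurone. The demand is a nucleophilic oxidant under conditions that keep aryl silyl ethers; the relative configuration is unimportant.

**6 to 5.** Three O–Si bonds are cut. Free phenoxides would close the enone to peroxide anion, and the 4'-oxygen must stay masked until the trigger. Silylating after the condensation keeps the silyl ethers away from hot alkali and avoids the enolisable benzofuranone stage. The gain is one reagent and one operation for three positions. The demand is complete silylation of the 4'-hydroxyl between two prenyl groups in an acid-free medium.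

**5 to 3 + 4.** The exocyclic C=C bond between benzofuranone C2 and the benzylic carbon is cut. This aldol-condensation retron divides the molecule into ring A with two carbons of ring C and ring B with the third. The gain is a convergent union of two small pieces. The demand is a base-mediated, not acid-mediated, condensation of unprotected phenols under thermodynamic control to the Z isomer.

**3 to 1 + 2.** The two aryl–CH2 bonds ortho to the hydroxyl are cut. The ring is symmetric and its para position is occupied by the formyl group, so the only selectivity question is carbon against oxygen alkylation. The gain is two commodity chemicals. The demand is a medium that favours C-alkylation of the phenoxide and attachment through the primary carbon of the allyl unit.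

## Other disconnections considered

**Alternative 1:** The cut runs through ring A at C4a–C8a, so the phloroglucinol ring is grown from a polyketide chain instead of being bought.
- Forward key step: the cinnamoylmethyl pyrone A1 would be treated with Mg(OMe)2 in methanol. Methoxide opens the lactone to a magnesium-chelated 3,5,7-triketo ester, whose C6 carbanion acylates on the ester carbon (Claisen mode) and aromatises to chalcone A2.
- In its favour: the reaction type is well precedented for polyketide-derived phloroglucinols, the chelate steers towards Claisen and away from aldol closure, and the 5,7-dioxygenation arises without a regiochemical decision. On precedent for the key step this alternative is better than the chosen plan.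
- Against it here: ring A is the one part of the target that can be bought already carrying two ring C carbons (compound 4), so the step builds what is available. The enone of A1 is exposed to methoxide and to oxa-Michael closure to a flavanone. A2 still lacks ring C and the C3 oxygen, so a protection, an alkaline peroxide oxidation (prone to aurone formation for a 6'-oxygenated chalcone) and an acidic removal of the ring B acetal would follow. That last step is the threat to the prenylphenol that the chosen plan avoids.
- Comparison: on structure the plans are equal in how ring B is made, since both use 3. On mechanism the alternative puts its certainty on the easy ring and leaves the hard ring to a less selective oxidation, while the chosen plan spends its one unproven step on exactly that problem. On step economy about eight operations from 3 stand against four.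

**Alternative 2:** The cut removes the C2–C3 bond and the C4–O bond together, masking C2–C3–C4 of ring C as an isoxazole.
- Forward key step: nitrile oxide A3, generated in situ from the aldoxime, would add to alkynyl boronate A4 to give isoxazol-4-yl boronate A5 with boron on the future C3. Oxidation of C–B to C–OH, N–O cleavage (for example Mo(CO)6 in wet acetonitrile) and acid-mediated closure with loss of ammonia and of the acetals would complete ring C.
- In its favour: the plan is convergent, the C3 oxygen is placed regiospecifically through boron, and there is no aurone/flavonol ambiguity. The cycloaddition and its regiochemistry are known for substituted alkynyl boronates, so this key step is better precedented than the chosen one.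
- Against it here: making A3 requires N-chlorination of an oxime next to two trisubstituted alkenes, and the nitrile oxide can add to those alkenes or dimerise while the di-ortho-substituted, electron-rich alkyne A4 reacts slowly. A4 needs several steps of its own. The unmasking passes through oxidation-prone 4-hydroxyisoxazole and α-hydroxy enaminone stages and ends with acid on four acetals beside the prenylphenol.
- Comparison: on structure the two plans are equal in convergence; the alternative forms a core C–C bond in its key step, the chosen plan a C–O bond. On mechanism its key step stands on firmer ground, but three uncertain unmasking steps follow, whereas the chosen relay delivers the oxidised ring C in one operation. On step economy roughly twelve operations stand against five.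

**Alternative 3:** The cut removes the two aryl–CH2 bonds of ring B from a finished flavonol.
- Forward key step: dibromide A6 would couple twice with prenylzinc bromide A7 under Pd(OAc)2 and the biaryl phosphine CPhos to give A8; acidic removal of four acetals would follow.
- In its favour: the prenyl groups are absent while ring C is made, so A6 can be assembled by any classical flavonol synthesis, including those that use halogens or electrophilic oxidants. Here the alternative is better than the chosen plan, because core construction rests entirely on established reactions. The linear-selective coupling is a known reaction type for aryl bromides, and a late common intermediate would serve analogues.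
- Against it here: both bromides flank the 4'-acetal, so each coupling is ortho-hindered and the second occurs on a more electron-rich ring. Linear selectivity must hold twice, and linear/branched isomers would be hard to separate. The pyranone carbonyl and neighbouring acetals can bind zinc. The last step again exposes both ortho-prenylphenol units to acid.
- Comparison: on structure the same bonds are made in both plans, but the chosen plan installs the prenyl groups first on a cheap small molecule and the alternative installs them last on the most valuable intermediate. On mechanism the alternative uses proven reaction classes throughout, against one unproven step in the chosen plan. On step economy about seven operations stand against five, and only the chosen route finishes without acid.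

Key step: step 5

Remark on the chemistry: the three silyl ethers of 7 are assumed to be cleaved before the skeletal events, so intermediates 8 to 10 are written desilylated and neutral; any other order of silyl loss converges on the same product.

## Route

Step 1
Reactants: 1 4-hydroxybenzaldehyde; 2 prenyl bromide (1-bromo-3-methylbut-2-ene)
Product: 3 4-hydroxy-3,5-bis(3-methylbut-2-en-1-yl)benzaldehyde
Conditions: KOH (10% aq), 2 (2.5 equiv), rt; mono-prenylated material resubmitted
Reagents that add atoms: none
Why: Ortho C-alkylation of a phenoxide in water, where hydrogen bonding to the phenoxide oxygen favours attack through carbon; SN2 at the primary carbon of 2 gives the linear prenyl group, and the blocked para position and ring symmetry leave no regiochemical choice.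

Step 2
Reactants: 3 4-hydroxy-3,5-bis(3-methylbut-2-en-1-yl)benzaldehyde; 4 4,6-dihydroxybenzofuran-3(2H)-one
Product: 5 (Z)-4,6-dihydroxy-2-[4-hydroxy-3,5-bis(3-methylbut-2-en-1-yl)benzylidene]benzofuran-3(2H)-one
Conditions: KOH (50% aq), MeOH, 60 °C, Ar; then AcOH, 0 °C
Reagents that add atoms: none
Why: Aldol condensation of the benzofuranone C2 methylene with the aldehyde followed by E1cB dehydration, a standard route to polyhydroxyaurones; the Z isomer (aryl syn to O1, away from the carbonyl) is the thermodynamic product, and base instead of acid spares the prenyl groups.

Step 3
Reactants: 5 (Z)-4,6-dihydroxy-2-[4-hydroxy-3,5-bis(3-methylbut-2-en-1-yl)benzylidene]benzofuran-3(2H)-one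
Product: 6 (Z)-4,6-bis(triisopropylsilyloxy)-2-[3,5-bis(3-methylbut-2-en-1-yl)-4-(triisopropylsilyloxy)benzylidene]benzofuran-3(2H)-one
Conditions: TIPSOTf (3.6 equiv), 2,6-lutidine, CH2Cl2, 0 °C to rt
Reagents that add atoms: triisopropylsilyl trifluoromethanesulfonate, CC(C)[Si](C(C)C)(C(C)C)OS(=O)(=O)C(F)(F)F
Why: O-silylation of phenols; the silyl triflate is reactive enough for the 4'-hydroxyl between two CH2 groups, the hindered base keeps the medium free of acid, and the aurone has no enolisable position that could be silylated.

Step 4
Reactants: 6 (Z)-4,6-bis(triisopropylsilyloxy)-2-[3,5-bis(3-methylbut-2-en-1-yl)-4-(triisopropylsilyloxy)benzylidene]benzofuran-3(2H)-one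
Product: 7 racemic (2S*,3'S*)-4,6-bis(triisopropylsilyloxy)-3'-[3,5-bis(3-methylbut-2-en-1-yl)-4-(triisopropylsilyloxy)phenyl]-3H-spiro[benzofuran-2,2'-oxiran]-3-one (aryl cis to O1; the 2S,3'S enantiomer is drawn)
Conditions: t-BuOOH (in decane), DBU, CH2Cl2, 0 °C to rt
Reagents that add atoms: tert-butyl hydroperoxide, CC(C)(C)OO
Why: Weitz–Scheffer nucleophilic epoxidation: the peroxide anion adds to the exocyclic β-carbon and the enolate closes on oxygen with loss of tert-butoxide, which leaves the electron-rich prenyl alkenes alone, while the anhydrous amine base spares the aryl silyl ethers; the two new stereocentres are set relative to each other by closure through the rotamer with aryl anti to the carbonyl, the product is racemic, and both centres are erased in step 5.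

Step 5
Reactants: 7 racemic (2S*,3'S*)-4,6-bis(triisopropylsilyloxy)-3'-[3,5-bis(3-methylbut-2-en-1-yl)-4-(triisopropylsilyloxy)phenyl]-3H-spiro[benzofuran-2,2'-oxiran]-3-one
Product: 11 3,5,7-trihydroxy-2-[4-hydroxy-3,5-bis(3-methylbut-2-en-1-yl)phenyl]-4H-chromen-4-one, via desilylated spiro-epoxide 8 (not isolated), via quinone methide 1,2-diketone 9 (not isolated), via 2-arylchroman-3,4-dione 10 (not isolated)
Conditions: TBAF (4 equiv), THF, Ar, 0 °C to rt; then AcOH
Reagents that add atoms: none
Why: Proposed new method: fluoride cleaves the three Si–O bonds, and the 4'-phenoxide of 8, para to the benzylic epoxide carbon, pushes electrons through ring B to break the benzylic C–O bond, giving a para-quinone methide with a hemiketal alkoxide on the former spiro carbon. That alkoxide collapses to a 1,2-diketone and expels the ring A phenoxide (9), which adds 1,6 to the exocyclic quinone methide carbon, forming O1–C2, closing ring C in a 6-exo-trig mode and re-aromatising ring B (10). Enolisation of the chroman-3,4-dione then gives the hydrogen-bonded flavonol 11. The closest known reaction types are the Auwers flavonol synthesis, in which alkali ring-expands an aurone dibromide, and the fluoride-induced formation of para-quinone methides from 4-silyloxybenzyl derivatives. No stereocentre remains: the transient C2 centre of 10 is lost on enolisation and both epoxide centres of 7 are destroyed, so the configuration of 7 is immaterial. The selectivity needed is oxygen capture of the quinone methide through the six-membered transition state instead of return to the five-membered hemiketal; the return is reversible, whereas 1,6-addition restores aromaticity and is followed by irreversible enolisation, and after desilylation the two ortho oxygens of ring A are equivalent, so either closes to the same product. The halogen-free, acid-free conditions leave both prenyl groups intact, and air is excluded because flavonol anions are oxidised by O2.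

## Compound list

1 | 4-hydroxybenzaldehyde | O=Cc1ccc(O)cc1 | starting material
2 | prenyl bromide (1-bromo-3-methylbut-2-ene) | CC(C)=CCBr | starting material
3 | 4-hydroxy-3,5-bis(3-methylbut-2-en-1-yl)benzaldehyde | CC(C)=CCc1cc(C=O)cc(CC=C(C)C)c1O | intermediate
4 | 4,6-dihydroxybenzofuran-3(2H)-one | O=C1COc2cc(O)cc(O)c12 | starting material
5 | (Z)-4,6-dihydroxy-2-[4-hydroxy-3,5-bis(3-methylbut-2-en-1-yl)benzylidene]benzofuran-3(2H)-one | O=C1/C(=C/c2cc(CC=C(C)C)c(O)c(CC=C(C)C)c2)Oc2cc(O)cc(O)c12 | intermediate
6 | (Z)-4,6-bis(triisopropylsilyloxy)-2-[3,5-bis(3-methylbut-2-en-1-yl)-4-(triisopropylsilyloxy)benzylidene]benzofuran-3(2H)-one | O=C1/C(=C/c2cc(CC=C(C)C)c(O[Si](C(C)C)(C(C)C)C(C)C)c(CC=C(C)C)c2)Oc2cc(O[Si](C(C)C)(C(C)C)C(C)C)cc(O[Si](C(C)C)(C(C)C)C(C)C)c12 | intermediate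
7 | racemic (2S*,3'S*)-4,6-bis(triisopropylsilyloxy)-3'-[3,5-bis(3-methylbut-2-en-1-yl)-4-(triisopropylsilyloxy)phenyl]-3H-spiro[benzofuran-2,2'-oxiran]-3-one (2S,3'S enantiomer drawn) | O=C1c2c(O[Si](C(C)C)(C(C)C)C(C)C)cc(O[Si](C(C)C)(C(C)C)C(C)C)cc2O[C@]12O[C@H]2c1cc(CC=C(C)C)c(O[Si](C(C)C)(C(C)C)C(C)C)c(CC=C(C)C)c1 | intermediate
8 | racemic (2S*,3'S*)-4,6-dihydroxy-3'-[4-hydroxy-3,5-bis(3-methylbut-2-en-1-yl)phenyl]-3H-spiro[benzofuran-2,2'-oxiran]-3-one (2S,3'S enantiomer drawn; present as its phenoxides, not isolated) | O=C1c2c(O)cc(O)cc2O[C@]12O[C@H]2c1cc(CC=C(C)C)c(O)c(CC=C(C)C)c1 | intermediate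
9 | 3-[3,5-bis(3-methylbut-2-en-1-yl)-4-oxocyclohexa-2,5-dien-1-ylidene]-1-(2,4,6-trihydroxyphenyl)propane-1,2-dione (not isolated) | O=C(C(=O)C=C1C=C(CC=C(C)C)C(=O)C(CC=C(C)C)=C1)c1c(O)cc(O)cc1O | intermediate
10 | racemic 5,7-dihydroxy-2-[4-hydroxy-3,5-bis(3-methylbut-2-en-1-yl)phenyl]chroman-3,4-dione (not isolated) | O=C1C(=O)c2c(O)cc(O)cc2OC1c1cc(CC=C(C)C)c(O)c(CC=C(C)C)c1 | intermediate
11 | 3,5,7-trihydroxy-2-[4-hydroxy-3,5-bis(3-methylbut-2-en-1-yl)phenyl]-4H-chromen-4-one | CC(C)=CCc1cc(-c2oc3cc(O)cc(O)c3c(=O)c2O)cc(CC=C(C)C)c1O | target

## Step count and least certain steps

Total step count: 5. Longest linear sequence: 5 steps (1 to 3 to 5 to 6 to 7 to 11).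

**Step 5 (key step, proposed new method).**
- Most likely failure: diversion of the quinone methide before ring closure, by intermolecular addition of phenoxide, fluoride or water or by stalling at the ring-opened hemiketal stage. This is more likely here because expulsion of the ring A oxygen from a ring already carrying two phenoxide charges is slower. Oxidative breakdown of the flavonol anion is a second risk if air enters.
- Fallback (known chemistry, from 3 back to 11): aldehyde 3 is converted with chloromethyl methyl ether and iPr2NEt into 4-(methoxymethoxy)-3,5-bis(3-methylbut-2-en-1-yl)benzaldehyde F1. Claisen–Schmidt condensation with commercial 2'-hydroxy-4',6'-bis(methoxymethoxy)acetophenone (KOH, EtOH) gives (E)-2'-hydroxy-4,4',6'-tris(methoxymethoxy)-3,5-bis(3-methylbut-2-en-1-yl)chalcone F2. Algar–Flynn–Oyamada oxidation (H2O2, NaOH, MeOH, 0 °C) gives 3-hydroxy-5,7-bis(methoxymethoxy)-2-[4-(methoxymethoxy)-3,5-bis(3-methylbut-2-en-1-yl)phenyl]-4H-chromen-4-one F3. Dilute HCl in MeOH, at the lowest temperature that removes the acetals, returns 11. This path is longer, may lose material to aurone formation in the oxidation, and ends with acid.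

**Step 4.**
- Most likely failure: slow conjugate addition of the peroxide anion to an enone deactivated by three oxygen donors, and loss of a ring A silyl group under the basic conditions, after which the phenoxide switches the enone off.
- Fallback (from 3 and 4 back to 7): the oxirane is built by C–C bond formation instead of oxidation. Aldehyde 3 is silylated (TIPSOTf, 2,6-lutidine) to 4-(triisopropylsilyloxy)-3,5-bis(3-methylbut-2-en-1-yl)benzaldehyde F4. Compound 4 is silylated (TIPSCl, imidazole, DMF) to 4,6-bis(triisopropylsilyloxy)benzofuran-3(2H)-one F5. F5 is chlorinated through its lithium enolate (LiN(SiMe3)2, then C2Cl6, THF, −78 °C) to racemic 2-chloro-4,6-bis(triisopropylsilyloxy)benzofuran-3(2H)-one F6, which is used at once. Darzens condensation of F6 with F4 (LiN(SiMe3)2, THF, −78 to 0 °C) should favour the epoxide with aryl anti to the carbonyl and rejoins the route at 7. A lack of diastereocontrol would be harmless, since both centres are erased in step 5.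

**Step 1.**
- Most likely failure: competing O-alkylation and incomplete second C-alkylation, because the formyl group withdraws the electron density needed at the ortho carbons; a third alkylation to a dienone is also possible.
- Fallback (from 2 back to 3): the formyl group is introduced after the prenyl groups. 4-Bromophenol, whose phenoxide is a better carbon nucleophile, is o,o'-diprenylated with 2 in aqueous NaOH to 4-bromo-2,6-bis(3-methylbut-2-en-1-yl)phenol F7. Deprotonation (NaH), bromine–lithium exchange (t-BuLi, THF, −78 °C) and quench with DMF return aldehyde 3.

**Step 2.**
- Most likely failure: sluggish addition to the aldehyde, which is a vinylogous carboxylate under the conditions, together with air oxidation of the benzofuranone anion during prolonged heating in alkali.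
- Fallback (from 3 and 4 back to 5): the classical condensation in hot acetic anhydride, in which the phenols are acetylated and the aldehyde stays electrophilic, gives (Z)-4,6-diacetoxy-2-[4-acetoxy-3,5-bis(3-methylbut-2-en-1-yl)benzylidene]benzofuran-3(2H)-one F8. Methanolysis (K2CO3, MeOH, 0 °C, Ar) returns 5.

## Further compounds

F1 | step 5 | 4-(methoxymethoxy)-3,5-bis(3-methylbut-2-en-1-yl)benzaldehyde | COCOc1c(CC=C(C)C)cc(C=O)cc1CC=C(C)C
F2 | step 5 | (E)-2'-hydroxy-4,4',6'-tris(methoxymethoxy)-3,5-bis(3-methylbut-2-en-1-yl)chalcone | COCOc1cc(O)c(C(=O)/C=C/c2cc(CC=C(C)C)c(OCOC)c(CC=C(C)C)c2)c(OCOC)c1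
F3 | step 5 | 3-hydroxy-5,7-bis(methoxymethoxy)-2-[4-(methoxymethoxy)-3,5-bis(3-methylbut-2-en-1-yl)phenyl]-4H-chromen-4-one | COCOc1cc(OCOC)c2c(=O)c(O)c(-c3cc(CC=C(C)C)c(OCOC)c(CC=C(C)C)c3)oc2c1
F4 | step 4 | 4-(triisopropylsilyloxy)-3,5-bis(3-methylbut-2-en-1-yl)benzaldehyde | CC(C)=CCc1cc(C=O)cc(CC=C(C)C)c1O[Si](C(C)C)(C(C)C)C(C)C
F5 | step 4 | 4,6-bis(triisopropylsilyloxy)benzofuran-3(2H)-one | O=C1COc2cc(O[Si](C(C)C)(C(C)C)C(C)C)cc(O[Si](C(C)C)(C(C)C)C(C)C)c12
F6 | step 4 | racemic 2-chloro-4,6-bis(triisopropylsilyloxy)benzofuran-3(2H)-one | O=C1C(Cl)Oc2cc(O[Si](C(C)C)(C(C)C)C(C)C)cc(O[Si](C(C)C)(C(C)C)C(C)C)c12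
F7 | step 1 | 4-bromo-2,6-bis(3-methylbut-2-en-1-yl)phenol | CC(C)=CCc1cc(Br)cc(CC=C(C)C)c1O
F8 | step 2 | (Z)-4,6-diacetoxy-2-[4-acetoxy-3,5-bis(3-methylbut-2-en-1-yl)benzylidene]benzofuran-3(2H)-one | O=C1/C(=C/c2cc(CC=C(C)C)c(OC(C)=O)c(CC=C(C)C)c2)Oc2cc(OC(C)=O)cc(OC(C)=O)c12
A1 | alternative 1 | 4-hydroxy-6-[(E)-4-[4-(methoxymethoxy)-3,5-bis(3-methylbut-2-en-1-yl)phenyl]-2-oxobut-3-en-1-yl]-2H-pyran-2-one | O=C(/C=C/c1cc(CC=C(C)C)c(OCOC)c(CC=C(C)C)c1)CC1=CC(O)=CC(=O)O1
A2 | alternative 1 | (E)-2',4',6'-trihydroxy-4-(methoxymethoxy)-3,5-bis(3-methylbut-2-en-1-yl)chalcone | O=C(/C=C/c1cc(CC=C(C)C)c(OCOC)c(CC=C(C)C)c1)c1c(O)cc(O)cc1O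
A3 | alternative 2 | 4-(methoxymethoxy)-3,5-bis(3-methylbut-2-en-1-yl)benzonitrile oxide | [O-][N+]#Cc1cc(CC=C(C)C)c(OCOC)c(CC=C(C)C)c1
A4 | alternative 2 | 4,4,5,5-tetramethyl-2-{[2,4,6-tris(methoxymethoxy)phenyl]ethynyl}-1,3,2-dioxaborolane | CC1(C)OB(C#Cc2c(OCOC)cc(OCOC)cc2OCOC)OC1(C)C
A5 | alternative 2 | 3-[4-(methoxymethoxy)-3,5-bis(3-methylbut-2-en-1-yl)phenyl]-4-(4,4,5,5-tetramethyl-1,3,2-dioxaborolan-2-yl)-5-[2,4,6-tris(methoxymethoxy)phenyl]isoxazole | CC1(C)OB(OC1(C)C)c1c(-c2cc(CC=C(C)C)c(OCOC)c(CC=C(C)C)c2)noc1-c1c(OCOC)cc(OCOC)cc1OCOC
A6 | alternative 3 | 2-[3,5-dibromo-4-(methoxymethoxy)phenyl]-3,5,7-tris(methoxymethoxy)-4H-chromen-4-one | COCOc1cc(OCOC)c2c(=O)c(OCOC)c(-c3cc(Br)c(OCOC)c(Br)c3)oc2c1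
A7 | alternative 3 | prenylzinc bromide | CC(C)=CC[Zn]Br
A8 | alternative 3 | 3,5,7-tris(methoxymethoxy)-2-[4-(methoxymethoxy)-3,5-bis(3-methylbut-2-en-1-yl)phenyl]-4H-chromen-4-one | COCOc1cc(OCOC)c2c(=O)c(OCOC)c(-c3cc(CC=C(C)C)c(OCOC)c(CC=C(C)C)c3)oc2c1
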